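**Retrosynthetic overview**

1. Pyran ring last: target 24 comes from 6-endo hydroalkoxylation (O2–C3 bond) of the hydroxymethyl chloro-ynenone 23.
2. 23 comes from 1,2-addition of the dienyne acetylide (fragment 1, 9) to chloro-enone 19 (fragment 2) at C4a, then oxidative 1,3-transposition to put the carbonyl at C6.
3. 19 comes from the symmetric 2,6-dichloro-p-quinol 11: an organocatalytic desymmetrising boronate oxa-Michael sets C7/C8; one chlorine stays as C5–Cl, the other activates C8a for hydroxymethylation and is then removed with kinetic protonation (C8a).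
4. 9 comes from crotonaldehyde 1 and alkenyl trifluoroborate 2 (iminium-catalysed conjugate alkenylation sets C5'), then Riley oxidation and Horner–Wadsworth–Emmons olefination.
5. Ring order: carbocycle (from arene 10) first, pyran last; ring atoms are cited by the isochromene numbering of the target.

Assumption: each chiral catalyst is used as the enantiomer or pseudoenantiomer that gives the configuration drawn (in step 1 and the fallback to step 6, swap for the antipode if the sense proves opposite), and where an epimer mixture is inconsequential (C–Cl carbon of 12–17, acetal carbon of F1, carbinol carbon of 21 and F3) the expected major epimer is drawn.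

**Fragment 1 (side chain)**

Step 1
Reactants: 1 (E)-but-2-enal; 2 potassium trifluoro(2-methylprop-1-en-1-yl)borate
Product: 4 (3S)-3,5-dimethylhex-4-en-1-ol, via aldehyde 3 (not isolated)
Conditions: (2R,5R)-5-benzyl-2-tert-butyl-3-methylimidazolidin-4-one·HCl (20 mol %), HF (1 equiv), DME, −20 °C; then NaBH4, EtOH, 0 °C
Reagents that add atoms: none
Why: Iminium-activated organocatalytic conjugate alkenylation (Friedel–Crafts-type addition of a vinyltrifluoroborate to an enal), in which the benzyl group of the imidazolidinone shields one face of the (E)-iminium of 1 so that the boron-bearing carbon of 2 adds to the β-carbon from the open face (tertiary β-boryl cation, then loss of BF3 to fluoride), setting the first stereocentre as S, after which NaBH4 reduces aldehyde 3 in the same flask.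

Step 2
Reactants: 4 (3S)-3,5-dimethylhex-4-en-1-ol
Product: 5 tert-butyl{[(3S)-3,5-dimethylhex-4-en-1-yl]oxy}dimethylsilane
Conditions: TBSCl, imidazole, CH2Cl2, 23 °C
Reagents that add atoms: tert-butyldimethylsilyl chloride, CC(C)(C)[Si](C)(C)Cl
Why: Standard silylation of the primary alcohol, which leaves the stereocentre untouched.

Step 3
Reactants: 5 tert-butyl{[(3S)-3,5-dimethylhex-4-en-1-yl]oxy}dimethylsilane
Product: 6 (2E,4S)-6-{[tert-butyl(dimethyl)silyl]oxy}-2,4-dimethylhex-2-enal
Conditions: SeO2, 1,4-dioxane, 80 °C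
Reagents that add atoms: selenium dioxide, O=[Se]=O
Why: Riley allylic oxidation, in which the ene reaction/[2,3]-sigmatropic shift sequence attacks the (E)-methyl at the disubstituted end of the trisubstituted alkene and carries it to the (E)-enal, fixing the C3'=C4' geometry while the allylic stereocentre on the other alkene carbon is not involved.

Step 4
Reactants: 6 (2E,4S)-6-{[tert-butyl(dimethyl)silyl]oxy}-2,4-dimethylhex-2-enal; 7 diethyl [3-(trimethylsilyl)prop-2-yn-1-yl]phosphonate
Product: 9 tert-butyl{[(3S,4E,6E)-3,5-dimethylnona-4,6-dien-8-yn-1-yl]oxy}dimethylsilane, via silylated dienyne 8 (not isolated)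
Conditions: LiN(SiMe3)2, THF, −78 → 0 °C; then K2CO3, MeOH, 23 °C
Reagents that add atoms: none
Why: Horner–Wadsworth–Emmons olefination with the lithiated propargylic phosphonate gives the (E)-enyne, and K2CO3/MeOH then removes the alkynyl silyl group in the same flask while the alkyl silyl ether survives.

**Fragment 2 (carbocycle)**

Step 5
Reactants: 10 2,6-dichloro-4-methylphenol
Product: 11 2,6-dichloro-4-hydroxy-4-methylcyclohexa-2,5-dien-1-one
Conditions: PhI(OAc)2, MeCN/H2O (3:1), 0 °C
Reagents that add atoms: water, O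
Why: Oxidative dearomatisation with a trivalent iodine reagent, in which the phenol is activated on oxygen and water attacks the para carbon to give the achiral, symmetric quinol whose two chlorines block the ortho positions.

Step 6
Reactants: 11 2,6-dichloro-4-hydroxy-4-methylcyclohexa-2,5-dien-1-one
Product: 14 (3aS,4S,7aS)-4,6-dichloro-2,2,7a-trimethyl-3a,7a-dihydro-1,3-benzodioxol-5(4H)-one, via boronate 12 (not isolated), via diol 13 (not isolated)
Conditions: PhB(OH)2 (1.2 equiv), N-[3,5-bis(trifluoromethyl)phenyl]-N'-(6'-methoxycinchonan-9-yl)thiourea (10 mol %; 9-epi-quinine or 9-epi-quinidine series, as the pseudoenantiomer that delivers 12), 4 Å MS, toluene, 0 → 23 °C; then pinacol, Me2C(OMe)2, camphorsulfonic acid, 23 °C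
Reagents that add atoms: phenylboronic acid, OB(O)c1ccccc1; 2,2-dimethoxypropane, COC(C)(C)OC
Why: Proposed new method: the tertiary quinol hydroxyl of 11 condenses reversibly with PhB(OH)2 to a boronic hemiester whose boron is bound by the quinuclidine nitrogen of the bifunctional catalyst (raising the nucleophilicity of the remaining B–OH oxygen) while the thiourea hydrogen-bonds the dienone carbonyl, so that this oxygen is delivered intramolecularly (5-exo-trig oxa-Michael) to one of the two enantiotopic β-carbons, which sets C7 and C8 together with the cis relationship enforced by the five-membered tether, the closest known reactions being the amine–thiourea-catalysed oxa-Michael addition of boronic acid hemiesters of acyclic γ-hydroxy enones and the chiral-acid-catalysed acetalisation/oxa-Michael desymmetrisation of p-quinols, neither shown for a boronic acid on a halogenated quinol; pinacol then strips boron and the freed diol is ketalised in the same flask.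

Step 7
Reactants: 14 (3aS,4S,7aS)-4,6-dichloro-2,2,7a-trimethyl-3a,7a-dihydro-1,3-benzodioxol-5(4H)-one
Product: 17 (3aS,4S,7aS)-4-({[tert-butyl(dimethyl)silyl]oxy}methyl)-4,6-dichloro-2,2,7a-trimethyl-3a,7a-dihydro-1,3-benzodioxol-5(4H)-one, via lithium enolate 15 (not isolated), via lithium alkoxide 16 (not isolated)
Conditions: LiN(i-Pr)2, THF, −78 °C; CH2O (gas); then TBSOTf, −78 → −40 °C
Reagents that add atoms: formaldehyde, C=O; tert-butyldimethylsilyl trifluoromethanesulfonate, CC(C)(C)[Si](C)(C)OS(=O)(=O)C(F)(F)F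
Why: Kinetic enolate aldol, in which LiN(i-Pr)2 removes the only α-hydrogen (on the chlorine-bearing carbon), the chloro-enolate adds to monomeric formaldehyde to install C1 and the alkoxide is silylated before it can close to an epoxide, the configuration of the quaternary C–Cl carbon being irrelevant because step 8 planarises it.

Step 8
Reactants: 17 (3aS,4S,7aS)-4-({[tert-butyl(dimethyl)silyl]oxy}methyl)-4,6-dichloro-2,2,7a-trimethyl-3a,7a-dihydro-1,3-benzodioxol-5(4H)-one
Product: 19 (3aR,4S,7aS)-4-({[tert-butyl(dimethyl)silyl]oxy}methyl)-6-chloro-2,2,7a-trimethyl-3a,7a-dihydro-1,3-benzodioxol-5(4H)-one, via samarium enolate 18 (not isolated)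
Conditions: SmI2 (2.2 equiv), THF/MeOH, −78 °C
Reagents that add atoms: none
Why: Reductive dehalogenation of an α-chloro ketone with SmI2, in which two electron transfers cleave the C–Cl bond α to the ketone (the vinylic chloride is inert) and the samarium enolate is protonated by MeOH at −78 °C on the convex face, anti to the cis-fused dioxolane, which places H on the β face and the CH2OSi group cis to both oxygens (the all-cis triad, C8a of the target).

**Union and endgame**

Step 9
Reactants: 9 tert-butyl{[(3S,4E,6E)-3,5-dimethylnona-4,6-dien-8-yn-1-yl]oxy}dimethylsilane; 19 (3aR,4S,7aS)-4-({[tert-butyl(dimethyl)silyl]oxy}methyl)-6-chloro-2,2,7a-trimethyl-3a,7a-dihydro-1,3-benzodioxol-5(4H)-one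
Product: 21 (3aR,4S,5R,7aS)-4-({[tert-butyl(dimethyl)silyl]oxy}methyl)-5-[(3E,5E,7S)-9-{[tert-butyl(dimethyl)silyl]oxy}-5,7-dimethylnona-3,5-dien-1-yn-1-yl]-6-chloro-2,2,7a-trimethyl-3a,4,5,7a-tetrahydro-1,3-benzodioxol-5-ol, via lithium acetylide 20 (not isolated)
Conditions: 9, n-BuLi, THF, −78 °C; then 19, −78 °C; H2O
Reagents that add atoms: none
Why: Carbonyl 1,2-addition of a lithium acetylide to the enone (a hard, slim nucleophile for which conjugate addition and enolisation are minor at −78 °C), forming the C4–C4a bond, with the new carbinol centre destroyed in step 10 and C8a no longer α to a carbonyl.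

Step 10
Reactants: 21 (3aR,4S,5R,7aS)-4-({[tert-butyl(dimethyl)silyl]oxy}methyl)-5-[(3E,5E,7S)-9-{[tert-butyl(dimethyl)silyl]oxy}-5,7-dimethylnona-3,5-dien-1-yn-1-yl]-6-chloro-2,2,7a-trimethyl-3a,4,5,7a-tetrahydro-1,3-benzodioxol-5-ol
Product: 22 (3aR,7S,7aR)-7-({[tert-butyl(dimethyl)silyl]oxy}methyl)-6-[(3E,5E,7S)-9-{[tert-butyl(dimethyl)silyl]oxy}-5,7-dimethylnona-3,5-dien-1-yn-1-yl]-5-chloro-2,2,3a-trimethyl-7,7a-dihydro-1,3-benzodioxol-4(3aH)-one
Conditions: [C5H5NH][CrO3Cl] (pyridinium chlorochromate), NaOAc, 4 Å MS, CH2Cl2, 23 °C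
Reagents that add atoms: none
Why: Babler–Dauben oxidative 1,3-transposition, in which the chromate ester of the tertiary allylic alcohol undergoes [3,3]-shift to the unsubstituted alkene terminus and is oxidised there, giving the β-alkynyl α-chloro enone (C6=O, C4a=C5–Cl) without touching the three ring stereocentres.

Step 11
Reactants: 22 (3aR,7S,7aR)-7-({[tert-butyl(dimethyl)silyl]oxy}methyl)-6-[(3E,5E,7S)-9-{[tert-butyl(dimethyl)silyl]oxy}-5,7-dimethylnona-3,5-dien-1-yn-1-yl]-5-chloro-2,2,3a-trimethyl-7,7a-dihydro-1,3-benzodioxol-4(3aH)-one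
Product: 24 (7R,8R,8aS)-5-chloro-7,8-dihydroxy-3-[(1E,3E,5S)-7-hydroxy-3,5-dimethylhepta-1,3-dien-1-yl]-7-methyl-1,7,8,8a-tetrahydro-6H-isochromen-6-one, via tetraol 23 (not isolated)
Conditions: CF3CO2H/H2O/THF (1:1:4), 0 → 23 °C; evaporate; then Ph3PAuNTf2 (5 mol %), THF, 23 °C
Reagents that add atoms: none
Why: Aqueous acid removes both silyl ethers and the acetonide before the acid-sensitive dienyl enol ether exists, and the cationic gold catalyst then effects 6-endo-dig hydroalkoxylation (cycloisomerisation) of the primary alcohol onto the alkyne carbon that is δ to the ketone and stabilised by the dienyl group, closing the pyran ring with no stereocentre involved.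

**Compound list**

1 | (E)-but-2-enal | C/C=C/C=O | starting material
2 | potassium trifluoro(2-methylprop-1-en-1-yl)borate | [K+].CC(C)=C[B-](F)(F)F | starting material
3 | (3S)-3,5-dimethylhex-4-enal | CC(C)=C[C@@H](C)CC=O | intermediate (not isolated)
4 | (3S)-3,5-dimethylhex-4-en-1-ol | CC(C)=C[C@@H](C)CCO | intermediate
5 | tert-butyl{[(3S)-3,5-dimethylhex-4-en-1-yl]oxy}dimethylsilane | CC(C)=C[C@@H](C)CCO[Si](C)(C)C(C)(C)C | intermediate
6 | (2E,4S)-6-{[tert-butyl(dimethyl)silyl]oxy}-2,4-dimethylhex-2-enal | O=C/C(C)=C/[C@@H](C)CCO[Si](C)(C)C(C)(C)C | intermediate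
7 | diethyl [3-(trimethylsilyl)prop-2-yn-1-yl]phosphonate | CCOP(=O)(CC#C[Si](C)(C)C)OCC | starting material
8 | tert-butyl{[(3S,4E,6E)-3,5-dimethyl-9-(trimethylsilyl)nona-4,6-dien-8-yn-1-yl]oxy}dimethylsilane | C[Si](C)(C)C#C/C=C/C(C)=C/[C@@H](C)CCO[Si](C)(C)C(C)(C)C | intermediate (not isolated)
9 | tert-butyl{[(3S,4E,6E)-3,5-dimethylnona-4,6-dien-8-yn-1-yl]oxy}dimethylsilane | C#C/C=C/C(C)=C/[C@@H](C)CCO[Si](C)(C)C(C)(C)C | intermediate
10 | 2,6-dichloro-4-methylphenol | Cc1cc(Cl)c(O)c(Cl)c1 | starting material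
11 | 2,6-dichloro-4-hydroxy-4-methylcyclohexa-2,5-dien-1-one | CC1(O)C=C(Cl)C(=O)C(Cl)=C1 | intermediate
12 | (3aS,4S,7aS)-4,6-dichloro-7a-methyl-2-phenyl-3a,7a-dihydro-1,3,2-benzodioxaborol-5(4H)-one (cis-fused cyclic phenylboronate) | O=C1C(Cl)=C[C@]2(C)OB(c3ccccc3)O[C@@H]2[C@@H]1Cl | intermediate (not isolated)
13 | (4S,5S,6S)-2,6-dichloro-4,5-dihydroxy-4-methylcyclohex-2-en-1-one (cis-diol) | O=C1C(Cl)=C[C@](C)(O)[C@H](O)[C@@H]1Cl | intermediate (not isolated)
14 | (3aS,4S,7aS)-4,6-dichloro-2,2,7a-trimethyl-3a,7a-dihydro-1,3-benzodioxol-5(4H)-one | O=C1C(Cl)=C[C@]2(C)OC(C)(C)O[C@@H]2[C@@H]1Cl | intermediate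
15 | lithium enolate of 14 (O–Li on C5, C4=C5) | [Li]OC1=C(Cl)[C@H]2OC(C)(C)O[C@@]2(C)C=C1Cl | intermediate (not isolated)
16 | lithium alkoxide of the 4-(hydroxymethyl) aldol adduct of 14 | O=C1C(Cl)=C[C@]2(C)OC(C)(C)O[C@@H]2[C@@]1(Cl)CO[Li] | intermediate (not isolated)
17 | (3aS,4S,7aS)-4-({[tert-butyl(dimethyl)silyl]oxy}methyl)-4,6-dichloro-2,2,7a-trimethyl-3a,7a-dihydro-1,3-benzodioxol-5(4H)-one | O=C1C(Cl)=C[C@]2(C)OC(C)(C)O[C@@H]2[C@@]1(Cl)CO[Si](C)(C)C(C)(C)C | intermediate
18 | diiodosamarium enolate of 19 (O–SmI2 on C5, C4=C5) | I[Sm](I)OC1=C(CO[Si](C)(C)C(C)(C)C)[C@H]2OC(C)(C)O[C@@]2(C)C=C1Cl | intermediate (not isolated)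
19 | (3aR,4S,7aS)-4-({[tert-butyl(dimethyl)silyl]oxy}methyl)-6-chloro-2,2,7a-trimethyl-3a,7a-dihydro-1,3-benzodioxol-5(4H)-one (all-cis) | O=C1C(Cl)=C[C@]2(C)OC(C)(C)O[C@@H]2[C@@H]1CO[Si](C)(C)C(C)(C)C | intermediate
20 | lithium acetylide of 9 | [Li]C#C/C=C/C(C)=C/[C@@H](C)CCO[Si](C)(C)C(C)(C)C | intermediate (not isolated)
21 | (3aR,4S,5R,7aS)-4-({[tert-butyl(dimethyl)silyl]oxy}methyl)-5-[(3E,5E,7S)-9-{[tert-butyl(dimethyl)silyl]oxy}-5,7-dimethylnona-3,5-dien-1-yn-1-yl]-6-chloro-2,2,7a-trimethyl-3a,4,5,7a-tetrahydro-1,3-benzodioxol-5-ol | O[C@]1(C#C/C=C/C(C)=C/[C@@H](C)CCO[Si](C)(C)C(C)(C)C)C(Cl)=C[C@]2(C)OC(C)(C)O[C@@H]2[C@@H]1CO[Si](C)(C)C(C)(C)C | intermediate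
22 | (3aR,7S,7aR)-7-({[tert-butyl(dimethyl)silyl]oxy}methyl)-6-[(3E,5E,7S)-9-{[tert-butyl(dimethyl)silyl]oxy}-5,7-dimethylnona-3,5-dien-1-yn-1-yl]-5-chloro-2,2,3a-trimethyl-7,7a-dihydro-1,3-benzodioxol-4(3aH)-one | CC1(C)O[C@@H]2[C@H](CO[Si](C)(C)C(C)(C)C)C(C#C/C=C/C(C)=C/[C@@H](C)CCO[Si](C)(C)C(C)(C)C)=C(Cl)C(=O)[C@]2(C)O1 | intermediate
23 | (4S,5R,6R)-2-chloro-5,6-dihydroxy-3-[(3E,5E,7S)-9-hydroxy-5,7-dimethylnona-3,5-dien-1-yn-1-yl]-4-(hydroxymethyl)-6-methylcyclohex-2-en-1-one | O=C1C(Cl)=C(C#C/C=C/C(C)=C/[C@@H](C)CCO)[C@@H](CO)[C@@H](O)[C@@]1(C)O | intermediate (not isolated)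
24 | (7R,8R,8aS)-5-chloro-7,8-dihydroxy-3-[(1E,3E,5S)-7-hydroxy-3,5-dimethylhepta-1,3-dien-1-yl]-7-methyl-1,7,8,8a-tetrahydro-6H-isochromen-6-one | CC(/C=C/C1=CC2=C(Cl)C(=O)[C@](C)(O)[C@H](O)[C@@H]2CO1)=C\[C@@H](C)CCO | target

**Step count and risk**

Total: 11 steps (4 for fragment 1, 4 for fragment 2, 3 from the union on). Longest linear sequence: 7 steps (10 → 24 through steps 5–11; equally 1 → 24 through steps 1–4 and 9–11).

The three steps most likely to fail:

Step 6 (the proposed new desymmetrisation). The risks are a low enantiomeric excess from reversible oxa-Michael addition on the α-chloro enone and slow alkylation of the amine catalyst by the α-chloro ketone. The fallback uses known chemistry and sets out from 11. A chiral phosphoric acid [(R)-3,3'-bis(2,4,6-triisopropylphenyl)-1,1'-binaphthyl-2,2'-diyl hydrogen phosphate, 5 mol %, CH2Cl2, 4 Å MS] catalyses acetalisation of the quinol hydroxyl with isobutyraldehyde followed by oxa-Michael closure of the hemiacetal, giving the 2-isopropyl dioxolane F1. Acid methanolysis (TsOH, MeOH) then frees diol 13, which is ketalised with 2,2-dimethoxypropane and camphorsulfonic acid, and the route is rejoined at 14.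

Step 8 (C8a set by kinetic protonation). The risk is protonation on the wrong face, giving the C4 epimer of 19. The fallback reverses the order of bond formation at that carbon and sets out from 14. SmI2/MeOH removes the α-chlorine first to give the dechloro ketone F2. Its kinetic lithium enolate [LiN(i-Pr)2, THF, −78 °C] is then hydroxymethylated with formaldehyde and silylated with TBSOTf. The carbon electrophile now enters on the face that the proton preferred, so the epimer that protonation disfavoured becomes the kinetic product, and the route is rejoined at 19.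

Step 10 (oxidative transposition). The risks are oxidation of the dienyne, a competing propargylic (Meyer–Schuster) pathway and a sluggish shift onto the chloro-alkene. The fallback separates transposition from oxidation and sets out from 21. Ph3SiOReO3 (2 mol %, Et2O, −50 °C) isomerises the tertiary alcohol to the conjugated secondary allylic alcohol F3, which Dess–Martin periodinane (NaHCO3, CH2Cl2, 0 °C) oxidises, and the route is rejoined at 22.

Further compounds
F1 | step 6 | (3aS,4S,7aS)-4,6-dichloro-7a-methyl-2-(propan-2-yl)-3a,7a-dihydro-1,3-benzodioxol-5(4H)-one (either acetal epimer) | O=C1C(Cl)=C[C@]2(C)OC(C(C)C)O[C@@H]2[C@@H]1Cl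
F2 | step 8 | (3aR,7aS)-6-chloro-2,2,7a-trimethyl-3a,7a-dihydro-1,3-benzodioxol-5(4H)-one | O=C1C(Cl)=C[C@]2(C)OC(C)(C)O[C@@H]2C1
F3 | step 10 | (3aS,4R,7S,7aR)-7-({[tert-butyl(dimethyl)silyl]oxy}methyl)-6-[(3E,5E,7S)-9-{[tert-butyl(dimethyl)silyl]oxy}-5,7-dimethylnona-3,5-dien-1-yn-1-yl]-5-chloro-2,2,3a-trimethyl-3a,4,7,7a-tetrahydro-1,3-benzodioxol-4-ol | CC1(C)O[C@@H]2[C@H](CO[Si](C)(C)C(C)(C)C)C(C#C/C=C/C(C)=C/[C@@H](C)CCO[Si](C)(C)C(C)(C)C)=C(Cl)[C@H](O)[C@]2(C)O1
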